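The target is cut at three bonds around C8 of cyclohexane ring C (naphtho[2,3-b]furan locants; primes for the benzofuran unit): C7–C8, C8–C2′ and O9–C3′. In one operation SmI2 joins C7 of an iodoalkyl chain to the aldehyde carbon C8 of an O-Boc salicylaldehyde (ring B), closing ring C; the alkoxide formed transfers Boc and expels it, so that O9–C9–C8a–C8 becomes an o-quinone methide that adds endo across C2′=C3′ of a 3-methylbenzofuran (ring A). The step exploits that C8 is both benzylic to phenolic O9 and the future chroman C4. The precursor is an open-chain iodo aldehyde plus a separate benzofuran; a C5 methoxy group steers the facial selectivity and is then exchanged for methyl.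

Key step: step 20

Locants: tetrahydronaphthofuran unit O1, C2, C3, C3a, C4, C4a, C5–C8, C8a, C9 (bearing O9), C9a (ring B is its benzene ring, ring C its cyclohexane ring); dihydrobenzofuran unit O1′, C2′, C3′, C3a′–C7a′ (ring A is its benzene ring). The target is (5S,8R,2′R,3′R).

Remark on the chemistry: in the o-quinone methide the peri methyl at C4 should hold the C5 substituent pseudoaxial and send the benzofuran to the opposite face of C8, whereas the target has the C5 methyl and the C8–C2′ bond cis; C5 is therefore carried through the key step as (R)-OMe and turned into (S)-CH3 with inversion in step 21.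

Step 1
Reactants: 1 2-methoxy-5-methylphenol
Product: 2 4-bromo-2-methoxy-5-methylphenol
Conditions: NBS, MeCN, 0 °C
Reagents that add atoms: N-bromosuccinimide, O=C1CCC(=O)N1Br
Why: Electrophilic aromatic bromination should go para to the free hydroxyl group, the strongest director, at the carbon next to the methyl group.

Step 2
Reactants: 2 4-bromo-2-methoxy-5-methylphenol; 3 chloroacetone
Product: 4 1-(4-bromo-2-methoxy-5-methylphenoxy)propan-2-one
Conditions: K2CO3, KI (cat.), acetone, 56 °C
Reagents that add atoms: none
Why: Williamson ether synthesis of the phenoxide with the reactive α-chloro ketone.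

Step 3
Reactants: 4 1-(4-bromo-2-methoxy-5-methylphenoxy)propan-2-one
Product: 5 5-bromo-7-methoxy-3,4-dimethylbenzofuran
Conditions: polyphosphoric acid, chlorobenzene, 100 °C
Reagents that add atoms: none
Why: Acid-mediated cyclodehydration of an aryloxyacetone (intramolecular Friedel–Crafts hydroxyalkylation, then loss of water) can close only onto the single free ortho carbon, between the ether oxygen and the methyl group.

Step 4
Reactants: 5 5-bromo-7-methoxy-3,4-dimethylbenzofuran
Product: 6 5-bromo-3,4-dimethylbenzofuran-7-ol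
Conditions: BBr3, CH2Cl2, −78 → 0 °C
Reagents that add atoms: none
Why: Lewis-acid cleavage of the aryl methyl ether, which the aryl bromide and the benzofuran should survive at low temperature.

Step 5
Reactants: 6 5-bromo-3,4-dimethylbenzofuran-7-ol
Product: 7 (5-bromo-3,4-dimethylbenzofuran-7-yl)oxy(tert-butyl)dimethylsilane
Conditions: TBSCl, imidazole, DMF, 23 °C
Reagents that add atoms: tert-butyldimethylsilyl chloride, CC(C)(C)[Si](C)(C)Cl
Why: Silylation of the phenol gives an ether that tolerates the Grignard, borane and methylation steps and is removed by fluoride.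

Step 6
Reactants: 7 (5-bromo-3,4-dimethylbenzofuran-7-yl)oxy(tert-butyl)dimethylsilane; 8 3-chloropropanoyl chloride
Product: 10 1-[7-(tert-butyldimethylsilyloxy)-3,4-dimethylbenzofuran-5-yl]-3-chloropropan-1-one, via aryl Grignard reagent 9 (not isolated)
Conditions: Mg, LiCl, THF, 40 °C; then 8, CuI (10 mol%), THF, −40 °C
Reagents that add atoms: none
Why: Magnesium insertion gives the aryl Grignard reagent, whose copper-catalysed acylation by the acid chloride should be faster than attack on the ketone formed or on the primary chloride.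

Step 7
Reactants: 10 1-[7-(tert-butyldimethylsilyloxy)-3,4-dimethylbenzofuran-5-yl]-3-chloropropan-1-one
Product: 11 (1R)-1-[7-(tert-butyldimethylsilyloxy)-3,4-dimethylbenzofuran-5-yl]-3-chloropropan-1-ol
Conditions: (S)-Me-CBS (10 mol%), BH3·SMe2, THF, −20 °C
Reagents that add atoms: none
Why: Corey–Bakshi–Shibata reduction, in which the (S)-oxazaborolidine treats the aryl group as the large substituent and should give the (R)-carbinol, as it does with 3-chloropropiophenone.

Step 8
Reactants: 11 (1R)-1-[7-(tert-butyldimethylsilyloxy)-3,4-dimethylbenzofuran-5-yl]-3-chloropropan-1-ol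
Product: 12 tert-butyl{[5-((1R)-3-chloro-1-methoxypropyl)-3,4-dimethylbenzofuran-7-yl]oxy}dimethylsilane
Conditions: MeOTf, 2,6-di-tert-butyl-4-methylpyridine, CH2Cl2, 0 → 23 °C
Reagents that add atoms: methyl trifluoromethanesulfonate, COS(=O)(=O)C(F)(F)F
Why: O-Methylation under non-basic conditions avoids oxetane formation from a γ-chloro alkoxide and keeps the configuration because the C–O bond is not touched.

Step 9
Reactants: 12 tert-butyl{[5-((1R)-3-chloro-1-methoxypropyl)-3,4-dimethylbenzofuran-7-yl]oxy}dimethylsilane
Product: 13 5-[(1R)-3-chloro-1-methoxypropyl]-3,4-dimethylbenzofuran-7-ol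
Conditions: TBAF, THF, 0 °C
Reagents that add atoms: none
Why: Fluoride cleaves the aryl silyl ether, while the alkyl chloride and the methyl ether are inert.

Step 10
Reactants: 13 5-[(1R)-3-chloro-1-methoxypropyl]-3,4-dimethylbenzofuran-7-ol
Product: 14 5-[(1R)-3-chloro-1-methoxypropyl]-7-hydroxy-3,4-dimethylbenzofuran-6-carbaldehyde
Conditions: MgCl2, Et3N, (CH2O)n, MeCN, 80 °C
Reagents that add atoms: formaldehyde (from paraformaldehyde), C=O
Why: Magnesium-phenoxide-directed ortho-formylation (Casnati–Skattebøl) can occur only at C6, the one free position ortho to the hydroxyl group.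

Step 11
Reactants: 14 5-[(1R)-3-chloro-1-methoxypropyl]-7-hydroxy-3,4-dimethylbenzofuran-6-carbaldehyde
Product: 15 tert-butyl {5-[(1R)-3-chloro-1-methoxypropyl]-6-formyl-3,4-dimethylbenzofuran-7-yl} carbonate
Conditions: Boc2O, i-Pr2NEt, DMAP (cat.), CH2Cl2, 0 °C
Reagents that add atoms: di-tert-butyl dicarbonate, CC(C)(C)OC(=O)OC(=O)OC(C)(C)C
Why: DMAP-catalysed acylation of the phenol gives the O-Boc salicylaldehyde needed for the later alkoxide-triggered o-quinone methide formation.

Step 12
Reactants: 15 tert-butyl {5-[(1R)-3-chloro-1-methoxypropyl]-6-formyl-3,4-dimethylbenzofuran-7-yl} carbonate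
Product: 16 tert-butyl {6-formyl-5-[(1R)-3-iodo-1-methoxypropyl]-3,4-dimethylbenzofuran-7-yl} carbonate
Conditions: NaI, acetone, 56 °C
Reagents that add atoms: sodium iodide, [Na+].[I-]
Why: Finkelstein exchange of the primary chloride is driven by precipitation of NaCl, and the carbonate and aldehyde do not react with iodide.

Step 13
Reactants: 17 2-methoxy-4-methylphenol; 3 chloroacetone
Product: 18 1-(2-methoxy-4-methylphenoxy)propan-2-one
Conditions: K2CO3, KI (cat.), acetone, 56 °C
Reagents that add atoms: none
Why: Williamson ether synthesis of the phenoxide with the α-chloro ketone.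

Step 14
Reactants: 18 1-(2-methoxy-4-methylphenoxy)propan-2-one
Product: 19 7-methoxy-3,5-dimethylbenzofuran
Conditions: polyphosphoric acid, chlorobenzene, 100 °C
Reagents that add atoms: none
Why: Cyclodehydration of the aryloxyacetone closes onto the only free carbon ortho to the ether oxygen and gives the 3-methylbenzofuran.

Step 15
Reactants: 19 7-methoxy-3,5-dimethylbenzofuran
Product: 20 3,5-dimethylbenzofuran-7-ol
Conditions: BBr3, CH2Cl2, −78 → 0 °C
Reagents that add atoms: none
Why: Lewis-acid cleavage of the aryl methyl ether.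

Step 16
Reactants: 20 3,5-dimethylbenzofuran-7-ol
Product: 21 7-hydroxy-3,5-dimethylbenzofuran-6-carbaldehyde
Conditions: MgCl2, Et3N, (CH2O)n, MeCN, 80 °C
Reagents that add atoms: formaldehyde (from paraformaldehyde), C=O
Why: Magnesium-phenoxide-directed ortho-formylation can occur only at C6′, between the hydroxyl and methyl groups, the one free ortho position.

Step 17
Reactants: 21 7-hydroxy-3,5-dimethylbenzofuran-6-carbaldehyde
Product: 22 3,5-dimethyl-7-(triisopropylsilyloxy)benzofuran-6-carbaldehyde
Conditions: TIPSOTf, 2,6-lutidine, CH2Cl2, 0 °C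
Reagents that add atoms: triisopropylsilyl trifluoromethanesulfonate, CC(C)[Si](C(C)C)(C(C)C)OS(=O)(=O)C(F)(F)F
Why: Silylation of the hindered phenol gives an ether stable to ylide, aqueous base, SmI2 and Grignard reagent and removable with fluoride.

Step 18
Reactants: 22 3,5-dimethyl-7-(triisopropylsilyloxy)benzofuran-6-carbaldehyde
Product: 23 (3,5-dimethyl-6-vinylbenzofuran-7-yl)oxytriisopropylsilane
Conditions: Ph3PCH3Br, KHMDS, THF, 0 °C
Reagents that add atoms: methyltriphenylphosphonium bromide, C[P+](c1ccccc1)(c1ccccc1)c1ccccc1.[Br-]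
Why: Wittig methylenation of the aryl aldehyde.

Step 19
Reactants: 23 (3,5-dimethyl-6-vinylbenzofuran-7-yl)oxytriisopropylsilane; 24 (E)-1-bromoprop-1-ene
Product: 26 {3,5-dimethyl-6-[(E)-pent-3-en-1-yl]benzofuran-7-yl}oxytriisopropylsilane, via B-alkyl-9-BBN adduct 25 (not isolated)
Conditions: 9-BBN, THF, 23 → 50 °C; then 24, Pd(dppf)Cl2 (5 mol%), K3PO4 (3 M in H2O), DMF, 23 °C
Reagents that add atoms: none
Why: Anti-Markovnikov hydroboration of the styrene followed by B-alkyl Suzuki–Miyaura coupling with the (E)-alkenyl bromide, which keeps the alkene geometry.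

Step 20
Reactants: 16 tert-butyl {6-formyl-5-[(1R)-3-iodo-1-methoxypropyl]-3,4-dimethylbenzofuran-7-yl} carbonate; 26 {3,5-dimethyl-6-[(E)-pent-3-en-1-yl]benzofuran-7-yl}oxytriisopropylsilane
Product: 29 (5R,8R,2′R,3′R)-5-methoxy-7′-O-triisopropylsilyl cycloadduct (target skeleton with OMe on the opposite face in place of the C5 methyl), via cyclised samarium alkoxide 27 (not isolated), via o-quinone methide 28 (not isolated)
Conditions: 26 (2 equiv), SmI2 (2.1 equiv, added to the end point), HMPA, THF, −78 °C; then −78 → 23 °C
Reagents that add atoms: none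
Why: SmI2 reduces the primary iodide (or the aldehyde to its ketyl) and the organosamarium carbon C7 adds to the aldehyde carbon C8; the trivalent samarium alkoxide 27 then takes over the Boc group from O9 and the phenoxide expels tert-butyl carbonate to give o-quinone methide 28, which is trapped by the electron-rich C2′=C3′ bond of 26 in an inverse-electron-demand hetero-Diels–Alder reaction. The closest known reactions are the intramolecular samarium Barbier cyclisation of iodo carbonyl compounds and the alkoxide-triggered generation and [4+2] trapping of o-quinone methides from O-Boc salicylaldehydes after addition of an organometallic reagent. Ring C closes by a 6-exo-trig addition to the carbonyl group, and the chroman ring by an asynchronous [4+2] cycloaddition in which C8 bonds to the nucleophilic C2′ and O9 to C3′, the tertiary benzylic carbon that carries the developing positive charge. The C8 configuration of 27 is erased in 28; there the peri methyl at C4 turns H5 into the ring plane and the C5 methoxy group pseudoaxial, so that 26 should add to the opposite face of C8 along the axial trajectory, which sets C8 (R) from C5 (R). The endo transition state, with the benzo ring of 26 stacked on ring B, places H8, H2′ and the C3′ methyl on one face, and the suprafacial addition makes the new ring fusion cis, which sets C2′ (R) and C3′ (R). The step needs reduction of the iodide without pinacol coupling (the aldehyde is shielded by two ortho groups), trapping of 28 faster than its tautomerisation or oligomerisation (26 in excess, low temperature) and no reduction of 28 (no excess SmI2).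

Step 21
Reactants: 29 (5R,8R,2′R,3′R)-5-methoxy-7′-O-triisopropylsilyl cycloadduct
Product: 30 (5S,8R,2′R,3′R)-7′-O-triisopropylsilyl ether of the target
Conditions: Ni(cod)2 (10 mol%), rac-BINAP (20 mol%), MeMgI, toluene, 23 °C
Reagents that add atoms: methylmagnesium iodide, C[Mg]I
Why: Stereospecific nickel-catalysed Kumada coupling of a benzylic methyl ether, in which zerovalent nickel should displace methoxide from the rear of the C5–O bond of the benzofuran-fused arene and pass the methyl group on to the same face, so that C5 is inverted to (S) and the methyl ends pseudoaxial and cis to C8–C2′, the unstrained arrangement.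

Step 22
Reactants: 30 (5S,8R,2′R,3′R)-7′-O-triisopropylsilyl ether of the target
Product: 31 target CNP0281983.1
Conditions: TBAF, THF, 0 °C
Reagents that add atoms: none
Why: Fluoride-mediated cleavage of the aryl silyl ether under neutral conditions should leave the acid-labile tertiary benzylic aryl ether at C3′ and the (E)-alkene untouched.

Compound list
1 | 2-methoxy-5-methylphenol | COc1ccc(C)cc1O | starting material
2 | 4-bromo-2-methoxy-5-methylphenol | COc1cc(Br)c(C)cc1O | intermediate
3 | chloroacetone | CC(=O)CCl | starting material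
4 | 1-(4-bromo-2-methoxy-5-methylphenoxy)propan-2-one | COc1cc(Br)c(C)cc1OCC(C)=O | intermediate
5 | 5-bromo-7-methoxy-3,4-dimethylbenzofuran | COc1cc(Br)c(C)c2c(C)coc12 | intermediate
6 | 5-bromo-3,4-dimethylbenzofuran-7-ol | Oc1cc(Br)c(C)c2c(C)coc12 | intermediate
7 | (5-bromo-3,4-dimethylbenzofuran-7-yl)oxy(tert-butyl)dimethylsilane | CC(C)(C)[Si](C)(C)Oc1cc(Br)c(C)c2c(C)coc12 | intermediate
8 | 3-chloropropanoyl chloride | O=C(Cl)CCCl | starting material
9 | [7-(tert-butyldimethylsilyloxy)-3,4-dimethylbenzofuran-5-yl]magnesium bromide (not isolated) | CC(C)(C)[Si](C)(C)Oc1cc([Mg]Br)c(C)c2c(C)coc12 | intermediate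
10 | 1-[7-(tert-butyldimethylsilyloxy)-3,4-dimethylbenzofuran-5-yl]-3-chloropropan-1-one | CC(C)(C)[Si](C)(C)Oc1cc(C(=O)CCCl)c(C)c2c(C)coc12 | intermediate
11 | (1R)-1-[7-(tert-butyldimethylsilyloxy)-3,4-dimethylbenzofuran-5-yl]-3-chloropropan-1-ol | CC(C)(C)[Si](C)(C)Oc1cc([C@H](O)CCCl)c(C)c2c(C)coc12 | intermediate
12 | tert-butyl{[5-((1R)-3-chloro-1-methoxypropyl)-3,4-dimethylbenzofuran-7-yl]oxy}dimethylsilane | CC(C)(C)[Si](C)(C)Oc1cc([C@H](OC)CCCl)c(C)c2c(C)coc12 | intermediate
13 | 5-[(1R)-3-chloro-1-methoxypropyl]-3,4-dimethylbenzofuran-7-ol | Oc1cc([C@H](OC)CCCl)c(C)c2c(C)coc12 | intermediate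
14 | 5-[(1R)-3-chloro-1-methoxypropyl]-7-hydroxy-3,4-dimethylbenzofuran-6-carbaldehyde | Cc1coc2c(O)c(C=O)c([C@H](OC)CCCl)c(C)c12 | intermediate
15 | tert-butyl {5-[(1R)-3-chloro-1-methoxypropyl]-6-formyl-3,4-dimethylbenzofuran-7-yl} carbonate | CC(C)(C)OC(=O)Oc1c(C=O)c([C@H](OC)CCCl)c(C)c2c(C)coc12 | intermediate
16 | tert-butyl {6-formyl-5-[(1R)-3-iodo-1-methoxypropyl]-3,4-dimethylbenzofuran-7-yl} carbonate | CC(C)(C)OC(=O)Oc1c(C=O)c([C@H](OC)CCI)c(C)c2c(C)coc12 | intermediate
17 | 2-methoxy-4-methylphenol | COc1cc(C)ccc1O | starting material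
18 | 1-(2-methoxy-4-methylphenoxy)propan-2-one | COc1cc(C)ccc1OCC(C)=O | intermediate
19 | 7-methoxy-3,5-dimethylbenzofuran | COc1cc(C)cc2c(C)coc12 | intermediate
20 | 3,5-dimethylbenzofuran-7-ol | Oc1cc(C)cc2c(C)coc12 | intermediate
21 | 7-hydroxy-3,5-dimethylbenzofuran-6-carbaldehyde | O=Cc1c(C)cc2c(C)coc2c1O | intermediate
22 | 3,5-dimethyl-7-(triisopropylsilyloxy)benzofuran-6-carbaldehyde | O=Cc1c(C)cc2c(C)coc2c1O[Si](C(C)C)(C(C)C)C(C)C | intermediate
23 | (3,5-dimethyl-6-vinylbenzofuran-7-yl)oxytriisopropylsilane | C=Cc1c(C)cc2c(C)coc2c1O[Si](C(C)C)(C(C)C)C(C)C | intermediate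
24 | (E)-1-bromoprop-1-ene | C/C=C/Br | starting material
25 | 9-{2-[3,5-dimethyl-7-(triisopropylsilyloxy)benzofuran-6-yl]ethyl}-9-borabicyclo[3.3.1]nonane (not isolated) | CC(C)[Si](Oc1c(CCB2C3CCCC2CCC3)c(C)cc2c(C)coc12)(C(C)C)C(C)C | intermediate
26 | {3,5-dimethyl-6-[(E)-pent-3-en-1-yl]benzofuran-7-yl}oxytriisopropylsilane | C/C=C/CCc1c(C)cc2c(C)coc2c1O[Si](C(C)C)(C(C)C)C(C)C | intermediate
27 | tert-butyl [(5R)-8-hydroxy-5-methoxy-3,4-dimethyl-5,6,7,8-tetrahydronaphtho[2,3-b]furan-9-yl] carbonate, both C8 epimers, present as its trivalent samarium alkoxide (not isolated) | Cc1coc2c(OC(=O)OC(C)(C)C)c3C(O)CC[C@@H](OC)c3c(C)c12 | intermediate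
28 | (5R)-5-methoxy-3,4-dimethyl-6,7-dihydro-5H-naphtho[2,3-b]furan-9-one, o-quinone methide with C8=C8a (not isolated) | O=C1C2=CCC[C@@H](OC)C2=C(C)c2c(C)coc12 | intermediate
29 | (5R,8R,2′R,3′R)-cycloadduct: C8 of the 5-methoxy-3,4-dimethyl-5,6,7,8-tetrahydronaphtho[2,3-b]furan unit bonded to C2′ and its O9 to C3′ of the 3′,5′-dimethyl-6′-[(E)-pent-3-enyl]-7′-(triisopropylsilyloxy)-2′,3′-dihydrobenzofuran unit | C/C=C/CCc1c(C)cc2c(c1O[Si](C(C)C)(C(C)C)C(C)C)O[C@@H]1[C@@H]3CC[C@@H](OC)c4c3c(c3occ(C)c3c4C)O[C@]21C | intermediate
30 | (5S,8R,2′R,3′R)-7′-O-triisopropylsilyl ether of the target (C5 methyl in place of OMe, on the face of the C8–C2′ bond) | C/C=C/CCc1c(C)cc2c(c1O[Si](C(C)C)(C(C)C)C(C)C)O[C@@H]1[C@@H]3CC[C@H](C)c4c3c(c3occ(C)c3c4C)O[C@]21C | intermediate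
31 | CNP0281983.1, (5S,8R,2′R,3′R) | C/C=C/CCc1c(C)cc2c(c1O)O[C@@H]1[C@@H]3CC[C@H](C)c4c3c(c3occ(C)c3c4C)O[C@]21C | target

Total step count: 22. Longest linear sequence: 15 steps (steps 1–12 and 20–22).

Steps most likely to fail

1. Step 20. The samarium ketyl may dimerise or be quenched before the ring closes, the trivalent samarium alkoxide may pass on the Boc group too slowly, and the o-quinone methide may tautomerise to the 7,8-alkene phenol or oligomerise before the moderately nucleophilic benzofuran traps it. Fallback: from 16 the ring would be closed by the Takai alkylchromium addition (CrCl2, catalytic cobalt phthalocyanine Co(C32H16N8), DMF, 23 °C) and carbinol 27 isolated as the free alcohol (no new compound, F0). Then 27 would be deprotonated with t-BuMgCl in THF at −78 °C in the presence of 26 and warmed to 23 °C, so that the magnesium alkoxide sets off Boc migration, elimination to 28 and cycloaddition, returning to the route at 29.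

2. Step 21. Oxidative addition into the hindered benzylic C–O bond may be slow, β-hydride elimination may give the 5,6-alkene, and magnesium salts may ionise the tertiary aryl ether at C3′. Fallback: from 29 the benzylic methyl ether would be cleaved oxidatively with DDQ in CH2Cl2/H2O to the C5 ketone F1, and Wittig methylenation (Ph3P=CH2, toluene, 80 °C) would give the exocyclic alkene F2. Hydrogen-atom-transfer hydrogenation (Mn(dpm)3, PhSiH3, t-BuOOH, i-PrOH, 23 °C) should then reduce this 1,1-disubstituted styrene in preference to the 1,2-disubstituted pentenyl alkene and deliver hydrogen to the tertiary benzylic radical so that the methyl ends pseudoaxial, returning to the route at 30.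

3. Step 10. Substitution at C6 may be slow because the position lies between the hydroxyl group and the branched side chain. Fallback: from 13 the carbon would be brought in by boron-templated ortho-hydroxymethylation (PhB(OH)2, (CH2O)n, cat. EtCO2H, toluene, 110 °C) to the 2-phenyl-4H-1,3,2-benzodioxaborin F3. Transesterification with pinacol would free the salicyl alcohol F4, and MnO2 in CH2Cl2 would oxidise its benzylic alcohol, returning to the route at 14.

Further compounds
F0 | step 20 | none | none
F1 | step 21 | (8R,2′R,3′R)-5-oxo analogue of 29 (C5 ketone) | C/C=C/CCc1c(C)cc2c(c1O[Si](C(C)C)(C(C)C)C(C)C)O[C@@H]1[C@@H]3CCC(=O)c4c3c(c3occ(C)c3c4C)O[C@]21C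
F2 | step 21 | (8R,2′R,3′R)-5-methylidene analogue of 29 | C/C=C/CCc1c(C)cc2c(c1O[Si](C(C)C)(C(C)C)C(C)C)O[C@@H]1[C@@H]3CCC(=C)c4c3c(c3occ(C)c3c4C)O[C@]21C
F3 | step 10 | 2-phenyl-4H-1,3,2-benzodioxaborin formed across O7 and C6 of 13 | Cc1coc2c3OB(c4ccccc4)OCc3c([C@H](OC)CCCl)c(C)c12
F4 | step 10 | 5-[(1R)-3-chloro-1-methoxypropyl]-6-(hydroxymethyl)-3,4-dimethylbenzofuran-7-ol | Cc1coc2c(O)c(CO)c([C@H](OC)CCCl)c(C)c12
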